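**Plan**
- Retrosynthesis: remove both benzyl groups, then cut the propyl–C(=O) bond of the 2-oxopentyl chain (thioester plus propylzinc), which leaves a CH2CO2tBu arm on ring A.
- Next cut the two neighbouring ring A bonds C6–CH2 and C1–C(=O) in one operation (aryne sigma-insertion). This gives an ortho-silylaryl triflate and the ring B aryl tert-butyl malonate; the malonate O-acyl bond and the ring B carboxyl (from olivetol) are cut last.
- Enabling feature: ring A carries the depside carbonyl on C1 and the CH2–C(=O) chain on C6, on adjacent ring carbons, and the oxygen on C2 flanks C1. A 3-oxygenated aryne can therefore take up a CH2–C(=O)OAr unit with defined regiochemistry.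
- Forward: no ring is built and both benzene rings are bought. The ring B phenol is acylated with the malonic half-ester, the aryne insertion joins ring A and creates the hindered depside carbonyl, the side chain is extended by three carbons, and the benzyl groups are removed.
- Stereochemistry: the target has no stereocentre and no stereogenic double bond; only regiochemistry has to be controlled (benzyloxy-directed aryne addition, hydrogen-bond-directed differentiation of the two ring B phenols).

Key step: step 12

Assumption: the target is made as the free acid and free phenol drawn, and propylzinc bromide is bought as its THF solution.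

**Step 1**
Reactants: 1 2-hydroxy-4-methoxybenzaldehyde
Product: 2 2-(benzyloxy)-4-methoxybenzaldehyde
Conditions: BnBr, K2CO3, DMF, rt
Reagents that add atoms: benzyl bromide, BrCc1ccccc1
Why: Williamson ether synthesis on the phenoxide should be clean, and the benzyl group is chosen so that it leaves together with the benzyl ester in the last step.

**Step 2**
Reactants: 2 2-(benzyloxy)-4-methoxybenzaldehyde
Product: 4 2-(benzyloxy)-4-methoxyphenol, via aryl formate 3 (not isolated)
Conditions: mCPBA, CH2Cl2, 0 °C to rt; aq. NaHCO3 wash; then K2CO3 (0.2 equiv), MeOH, rt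
Reagents that add atoms: 3-chloroperoxybenzoic acid, OOC(=O)c1cccc(Cl)c1
Why: Baeyer–Villiger (Dakin-type) oxidation of an ortho,para-dialkoxybenzaldehyde should proceed with aryl migration to the formate, which mild methanolysis converts into the phenol.

**Step 3**
Reactants: 4 2-(benzyloxy)-4-methoxyphenol
Product: 5 2-(benzyloxy)-4-methoxyphenyl propan-2-ylcarbamate
Conditions: i-PrNCO, Et3N (cat.), CH2Cl2, rt
Reagents that add atoms: isopropyl isocyanate, CC(C)N=C=O
Why: Base-catalysed addition of the phenol to the isocyanate (carbamoylation) should install a strong ortho-directing group that can later be removed under mild conditions.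

**Step 4**
Reactants: 5 2-(benzyloxy)-4-methoxyphenyl propan-2-ylcarbamate
Product: 9 2-(benzyloxy)-4-methoxy-6-(trimethylsilyl)phenyl propan-2-ylcarbamate, via N-silyl carbamate 6 (not isolated), via aryllithium 7 (not isolated), via bis-silyl carbamate 8 (not isolated)
Conditions: TBSOTf, TMEDA, Et2O, 0 °C to rt; n-BuLi, TMEDA, −78 °C; TMSCl, −78 °C to rt; aq. NaHSO4
Reagents that add atoms: chlorotrimethylsilane, C[Si](C)(C)Cl
Why: Directed ortho-metalation of the N-silylated carbamate should take place at C6, the only free position ortho to the carbamate; the aryllithium is silylated by TMSCl and the N-silyl group is lost on acidic work-up.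

**Step 5**
Reactants: 9 2-(benzyloxy)-4-methoxy-6-(trimethylsilyl)phenyl propan-2-ylcarbamate
Product: 11 2-(benzyloxy)-4-methoxy-6-(trimethylsilyl)phenyl trifluoromethanesulfonate, via silylphenol 10 (not isolated)
Conditions: DBU, Et2NH, MeCN, 40 °C; then PhNTf2, rt
Reagents that add atoms: N-phenylbis(trifluoromethanesulfonimide), O=S(=O)(N(c1ccccc1)S(=O)(=O)C(F)(F)F)C(F)(F)F
Why: E1cB cleavage of the secondary carbamate (the isocyanate is scavenged by diethylamine) should free the ortho-silyl phenoxide, which is O-sulfonylated in the same flask to give the ortho-silylaryl triflate.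

**Step 6**
Reactants: 12 olivetol (5-pentylbenzene-1,3-diol)
Product: 13 olivetolic acid (2,4-dihydroxy-6-pentylbenzoic acid)
Conditions: MeOMgOCO2Me (methyl magnesium carbonate, 2 M in DMF), 120 °C; then cold aq. HCl
Reagents that add atoms: methyl magnesium carbonate, COC(=O)O[Mg]OC
Why: Kolbe–Schmitt-type carboxylation through a magnesium chelate delivers CO2 ortho to a phenolic OH and is the established access to this salicylic acid from olivetol; any 2,6-dihydroxy isomer would be removed here.

**Step 7**
Reactants: 13 olivetolic acid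
Product: 14 benzyl 2,4-dihydroxy-6-pentylbenzoate
Conditions: BnBr, KHCO3, DMF, rt
Reagents that add atoms: benzyl bromide, BrCc1ccccc1
Why: Bicarbonate deprotonates only the carboxylic acid, so carboxylate O-alkylation should give the benzyl ester at room temperature without decarboxylation or phenol benzylation.

**Step 8**
Reactants: 14 benzyl 2,4-dihydroxy-6-pentylbenzoate
Product: 15 benzyl 2-hydroxy-4-(methoxymethoxy)-6-pentylbenzoate
Conditions: MOMCl (1.1 equiv), i-Pr2NEt, CH2Cl2, 0 °C
Reagents that add atoms: chloromethyl methyl ether, COCCl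
Why: The 2-OH is held in a hydrogen bond to the ester carbonyl, so acetal protection should occur selectively at the free, more acidic 4-OH.

**Step 9**
Reactants: 15 benzyl 2-hydroxy-4-(methoxymethoxy)-6-pentylbenzoate
Product: 16 benzyl 2-methoxy-4-(methoxymethoxy)-6-pentylbenzoate
Conditions: MeI, K2CO3, DMF, 40 °C
Reagents that add atoms: iodomethane, CI
Why: Williamson methylation of the remaining chelated phenol should proceed in DMF, while the MOM ether and the di-ortho-substituted benzyl ester are inert to carbonate.

**Step 10**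
Reactants: 16 benzyl 2-methoxy-4-(methoxymethoxy)-6-pentylbenzoate
Product: 17 benzyl 4-hydroxy-2-methoxy-6-pentylbenzoate
Conditions: conc. HCl (cat.), MeOH, 50 °C
Reagents that add atoms: none
Why: Acid-catalysed acetal exchange with methanol should free the 4-OH, and the hindered benzyl ester resists acid methanolysis.

**Step 11**
Reactants: 17 benzyl 4-hydroxy-2-methoxy-6-pentylbenzoate; 18 mono-tert-butyl malonate (3-tert-butoxy-3-oxopropanoic acid)
Product: 19 benzyl 4-[(3-tert-butoxy-3-oxopropanoyl)oxy]-2-methoxy-6-pentylbenzoate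
Conditions: DCC, DMAP (cat.), CH2Cl2, 0 °C to rt
Reagents that add atoms: none
Why: Steglich esterification should give the aryl ester, since carbodiimide activation of a malonic half-ester is readily trapped by a phenol under DMAP catalysis.

**Step 12**
Reactants: 11 2-(benzyloxy)-4-methoxy-6-(trimethylsilyl)phenyl trifluoromethanesulfonate; 19 benzyl 4-[(3-tert-butoxy-3-oxopropanoyl)oxy]-2-methoxy-6-pentylbenzoate
Product: 21 benzyl 4-{[2-(benzyloxy)-6-(2-tert-butoxy-2-oxoethyl)-4-methoxybenzoyl]oxy}-2-methoxy-6-pentylbenzoate, via aryne 20 (not isolated)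
Conditions: KF (3 equiv), 18-crown-6 (3 equiv), THF, 0 °C to rt; 11 (1.5 equiv) added slowly
Reagents that add atoms: none
Why: Proposed new method: fluoride removes the silyl group of 11 and triflate departs to give aryne 20 while the malonate 19 is deprotonated; the malonate carbon adds to the aryne carbon remote from the benzyloxy group, the aryl anion left next to that oxygen adds to the neighbouring aryl ester carbonyl, and the resulting benzocyclobutenoxide opens with strain relief to the tert-butyl arylacetate enolate, which is protonated by further 19. The closest known reaction type is the aryne acyl-alkylation, the insertion of arynes into the C–C sigma bond of beta-keto esters and dialkyl malonates; new here is a mixed aryl tert-butyl malonate whose aryloxy group must stay on the migrating carbonyl. No ring remains in the product: the only closure is the transient four-membered alkoxide (4-exo-trig attack of the aryl anion on the ester carbonyl), which reopens at once, and no stereocentre is formed. Regioselectivity is required and should come from the benzyloxy group at the aryne terminus, whose inductive effect and distortion of the triple bond send the nucleophile to the distal carbon and place the anion on the proximal one. Chemoselectivity between the two ester carbonyls is also required and should follow from the aryl ester being more electrophilic and far less hindered than the tert-butyl ester. Low temperature and slow release of the aryne are meant to hold back E1cB loss of the ring B phenoxide from 19.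

**Step 13**
Reactants: 21 benzyl 4-{[2-(benzyloxy)-6-(2-tert-butoxy-2-oxoethyl)-4-methoxybenzoyl]oxy}-2-methoxy-6-pentylbenzoate
Product: 22 [3-(benzyloxy)-2-({4-[(benzyloxy)carbonyl]-3-methoxy-5-pentylphenoxy}carbonyl)-5-methoxyphenyl]acetic acid
Conditions: TFA, CH2Cl2 (1:4), 0 °C to rt
Reagents that add atoms: none
Why: Acidolysis of the tert-butyl ester (loss of isobutene) should leave the benzyl ether, the benzyl ester and the aryl ester intact, and no base touches the acid.

**Step 14**
Reactants: 22 [3-(benzyloxy)-2-({4-[(benzyloxy)carbonyl]-3-methoxy-5-pentylphenoxy}carbonyl)-5-methoxyphenyl]acetic acid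
Product: 23 benzyl 4-({2-(benzyloxy)-6-[2-(ethylsulfanyl)-2-oxoethyl]-4-methoxybenzoyl}oxy)-2-methoxy-6-pentylbenzoate
Conditions: EtSH, DCC, DMAP (5 mol %), CH2Cl2, 0 °C
Reagents that add atoms: ethanethiol, CCS
Why: Steglich thioesterification should convert the unhindered arylacetic acid into the S-ethyl thioester, and keeping DMAP catalytic at 0 °C limits the lifetime of the carboxylate beside the aryl ester.

**Step 15**
Reactants: 23 benzyl 4-({2-(benzyloxy)-6-[2-(ethylsulfanyl)-2-oxoethyl]-4-methoxybenzoyl}oxy)-2-methoxy-6-pentylbenzoate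
Product: 24 benzyl 4-{[2-(benzyloxy)-4-methoxy-6-(2-oxopentyl)benzoyl]oxy}-2-methoxy-6-pentylbenzoate
Conditions: n-PrZnBr (0.5 M in THF, 2 equiv), PdCl2(PPh3)2 (5 mol %), toluene, rt
Reagents that add atoms: propylzinc bromide, CCC[Zn]Br
Why: Fukuyama coupling (insertion of zerovalent palladium into the C–S bond, transmetalation from zinc, reductive elimination) should give the ketone under neutral conditions that spare both benzoate esters and the acidic benzylic CH2.

**Step 16**
Reactants: 24 benzyl 4-{[2-(benzyloxy)-4-methoxy-6-(2-oxopentyl)benzoyl]oxy}-2-methoxy-6-pentylbenzoate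
Product: 25 4-{[2-hydroxy-4-methoxy-6-(2-oxopentyl)benzoyl]oxy}-2-methoxy-6-pentylbenzoic acid (target)
Conditions: H2 (1 atm), 10% Pd/C, EtOAc, rt
Reagents that add atoms: none
Why: Catalytic hydrogenolysis should cleave the benzyl ether and the benzyl ester together, and the neutral medium spares the dialkyl ketone and the depside ester and avoids enol-lactonisation of the ketone onto the depside carbonyl.

**Compound list**
1 | 2-hydroxy-4-methoxybenzaldehyde | COc1ccc(C=O)c(O)c1 | starting material
2 | 2-(benzyloxy)-4-methoxybenzaldehyde | COc1ccc(C=O)c(OCc2ccccc2)c1 | intermediate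
3 | 2-(benzyloxy)-4-methoxyphenyl formate | COc1ccc(OC=O)c(OCc2ccccc2)c1 | intermediate
4 | 2-(benzyloxy)-4-methoxyphenol | COc1ccc(O)c(OCc2ccccc2)c1 | intermediate
5 | 2-(benzyloxy)-4-methoxyphenyl propan-2-ylcarbamate | COc1ccc(OC(=O)NC(C)C)c(OCc2ccccc2)c1 | intermediate
6 | 2-(benzyloxy)-4-methoxyphenyl [tert-butyl(dimethyl)silyl](propan-2-yl)carbamate | COc1ccc(OC(=O)N(C(C)C)[Si](C)(C)C(C)(C)C)c(OCc2ccccc2)c1 | intermediate
7 | [3-(benzyloxy)-2-({[tert-butyl(dimethyl)silyl](propan-2-yl)carbamoyl}oxy)-5-methoxyphenyl]lithium | [Li]c1cc(OC)cc(OCc2ccccc2)c1OC(=O)N(C(C)C)[Si](C)(C)C(C)(C)C | intermediate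
8 | 2-(benzyloxy)-4-methoxy-6-(trimethylsilyl)phenyl [tert-butyl(dimethyl)silyl](propan-2-yl)carbamate | C[Si](C)(C)c1cc(OC)cc(OCc2ccccc2)c1OC(=O)N(C(C)C)[Si](C)(C)C(C)(C)C | intermediate
9 | 2-(benzyloxy)-4-methoxy-6-(trimethylsilyl)phenyl propan-2-ylcarbamate | C[Si](C)(C)c1cc(OC)cc(OCc2ccccc2)c1OC(=O)NC(C)C | intermediate
10 | 2-(benzyloxy)-4-methoxy-6-(trimethylsilyl)phenol | C[Si](C)(C)c1cc(OC)cc(OCc2ccccc2)c1O | intermediate
11 | 2-(benzyloxy)-4-methoxy-6-(trimethylsilyl)phenyl trifluoromethanesulfonate | C[Si](C)(C)c1cc(OC)cc(OCc2ccccc2)c1OS(=O)(=O)C(F)(F)F | intermediate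
12 | olivetol (5-pentylbenzene-1,3-diol) | CCCCCc1cc(O)cc(O)c1 | starting material
13 | olivetolic acid (2,4-dihydroxy-6-pentylbenzoic acid) | CCCCCc1cc(O)cc(O)c1C(=O)O | intermediate
14 | benzyl 2,4-dihydroxy-6-pentylbenzoate | CCCCCc1cc(O)cc(O)c1C(=O)OCc1ccccc1 | intermediate
15 | benzyl 2-hydroxy-4-(methoxymethoxy)-6-pentylbenzoate | CCCCCc1cc(OCOC)cc(O)c1C(=O)OCc1ccccc1 | intermediate
16 | benzyl 2-methoxy-4-(methoxymethoxy)-6-pentylbenzoate | CCCCCc1cc(OCOC)cc(OC)c1C(=O)OCc1ccccc1 | intermediate
17 | benzyl 4-hydroxy-2-methoxy-6-pentylbenzoate | CCCCCc1cc(O)cc(OC)c1C(=O)OCc1ccccc1 | intermediate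
18 | mono-tert-butyl malonate (3-tert-butoxy-3-oxopropanoic acid) | CC(C)(C)OC(=O)CC(=O)O | starting material
19 | benzyl 4-[(3-tert-butoxy-3-oxopropanoyl)oxy]-2-methoxy-6-pentylbenzoate | CCCCCc1cc(OC(=O)CC(=O)OC(C)(C)C)cc(OC)c1C(=O)OCc1ccccc1 | intermediate
20 | 3-(benzyloxy)-5-methoxybenzyne | COC1=CC#CC(OCc2ccccc2)=C1 | intermediate
21 | benzyl 4-{[2-(benzyloxy)-6-(2-tert-butoxy-2-oxoethyl)-4-methoxybenzoyl]oxy}-2-methoxy-6-pentylbenzoate | CCCCCc1cc(OC(=O)c2c(OCc3ccccc3)cc(OC)cc2CC(=O)OC(C)(C)C)cc(OC)c1C(=O)OCc1ccccc1 | intermediate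
22 | [3-(benzyloxy)-2-({4-[(benzyloxy)carbonyl]-3-methoxy-5-pentylphenoxy}carbonyl)-5-methoxyphenyl]acetic acid | CCCCCc1cc(OC(=O)c2c(OCc3ccccc3)cc(OC)cc2CC(=O)O)cc(OC)c1C(=O)OCc1ccccc1 | intermediate
23 | benzyl 4-({2-(benzyloxy)-6-[2-(ethylsulfanyl)-2-oxoethyl]-4-methoxybenzoyl}oxy)-2-methoxy-6-pentylbenzoate | CCCCCc1cc(OC(=O)c2c(OCc3ccccc3)cc(OC)cc2CC(=O)SCC)cc(OC)c1C(=O)OCc1ccccc1 | intermediate
24 | benzyl 4-{[2-(benzyloxy)-4-methoxy-6-(2-oxopentyl)benzoyl]oxy}-2-methoxy-6-pentylbenzoate | CCCCCc1cc(OC(=O)c2c(OCc3ccccc3)cc(OC)cc2CC(=O)CCC)cc(OC)c1C(=O)OCc1ccccc1 | intermediate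
25 | 4-{[2-hydroxy-4-methoxy-6-(2-oxopentyl)benzoyl]oxy}-2-methoxy-6-pentylbenzoic acid | CCCCCc1cc(OC(=O)c2c(O)cc(OC)cc2CC(=O)CCC)cc(OC)c1C(=O)O | target

**Step count**
Total: 16 steps (5 to the aryne precursor, 6 to the malonate, 5 from the key step to the target).
Longest linear sequence: 11 steps (olivetol 12 to target 25, steps 6 to 16).

**Steps most likely to fail**

Step 12. Before the enolate of 19 meets the aryne it may expel the ring B phenoxide by E1cB ketene formation, and the freed phenoxide would then be arylated on oxygen by the aryne. The aryl anion may also be protonated before it closes onto the ester carbonyl, which stops the sequence at plain alpha-arylation. The fallback makes the depside C–O bond by classical acylation and keeps the aryne insertion for a simple dialkyl malonate, where it is established. It sets out from 11 and 17 and returns at acid 22.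
- Silyl triflate 11 would be inserted into dimethyl malonate (KF, 18-crown-6, THF) to give methyl 2-(benzyloxy)-6-(2-methoxy-2-oxoethyl)-4-methoxybenzoate F1.
- Both methyl esters would be saponified (KOH, aq. DMSO, 80 °C) to 2-(benzyloxy)-6-(carboxymethyl)-4-methoxybenzoic acid F2.
- Acid-catalysed esterification in allyl alcohol at room temperature should touch only the unhindered arylacetic acid and give 2-(benzyloxy)-4-methoxy-6-[2-oxo-2-(prop-2-en-1-yloxy)ethyl]benzoic acid F3.
- The hindered benzoic acid would be joined to phenol 17 with trifluoroacetic anhydride in toluene (mixed-anhydride depside esterification) to give benzyl 4-({2-(benzyloxy)-4-methoxy-6-[2-oxo-2-(prop-2-en-1-yloxy)ethyl]benzoyl}oxy)-2-methoxy-6-pentylbenzoate F4.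
- Pd(PPh3)4 with PhSiH3 in CH2Cl2 would remove the allyl group and deliver 22, from which steps 14 to 16 follow unchanged.

Step 4. Metalation may occur at the wrong site, either at C3 between the two alkoxy groups or at the benzylic CH2 (followed by Wittig rearrangement), and the carbamoyl group may migrate by anionic Fries rearrangement on warming. The fallback places the silicon through a halogen instead of a C–H lithiation. It sets out from phenol 4 and returns at silylphenol 10.
- Amine-directed ortho-bromination (Br2, t-BuNH2, toluene, −78 °C) should give 2-(benzyloxy)-6-bromo-4-methoxyphenol F5.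
- Silylation with hexamethyldisilazane would give [2-(benzyloxy)-6-bromo-4-methoxyphenoxy](trimethyl)silane F6.
- n-BuLi in THF at −78 °C should trigger bromine–lithium exchange and a retro-Brook shift of silicon from oxygen to carbon, giving 10 after aqueous work-up.
- 10 is then triflated with PhNTf2 and DBU as in the second half of step 5 to reach 11.

Step 14. Once deprotonated by DMAP, the carboxylate of 22 may attack the adjacent aryl ester carbonyl and form a cyclic anhydride with release of the ring B phenoxide. Recombination at the other carbonyl would amount to acyl migration or loss of ring B. The activated arylacetic acid may also collapse to a ketene. The fallback avoids any base and skips the thioester. It sets out from 22 and returns at ketone 24.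
- Oxalyl chloride with catalytic DMF in CH2Cl2 would give benzyl 4-{[2-(benzyloxy)-6-(2-chloro-2-oxoethyl)-4-methoxybenzoyl]oxy}-2-methoxy-6-pentylbenzoate F7.
- F7 would be coupled directly with propylzinc bromide under Pd(PPh3)4 in THF at 0 °C (Negishi-type acylation) to give 24.

**Further compounds**
F1 | step 12 | methyl 2-(benzyloxy)-6-(2-methoxy-2-oxoethyl)-4-methoxybenzoate | COC(=O)Cc1cc(OC)cc(OCc2ccccc2)c1C(=O)OC
F2 | step 12 | 2-(benzyloxy)-6-(carboxymethyl)-4-methoxybenzoic acid | OC(=O)Cc1cc(OC)cc(OCc2ccccc2)c1C(=O)O
F3 | step 12 | 2-(benzyloxy)-4-methoxy-6-[2-oxo-2-(prop-2-en-1-yloxy)ethyl]benzoic acid | C=CCOC(=O)Cc1cc(OC)cc(OCc2ccccc2)c1C(=O)O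
F4 | step 12 | benzyl 4-({2-(benzyloxy)-4-methoxy-6-[2-oxo-2-(prop-2-en-1-yloxy)ethyl]benzoyl}oxy)-2-methoxy-6-pentylbenzoate | CCCCCc1cc(OC(=O)c2c(OCc3ccccc3)cc(OC)cc2CC(=O)OCC=C)cc(OC)c1C(=O)OCc1ccccc1
F5 | step 4 | 2-(benzyloxy)-6-bromo-4-methoxyphenol | COc1cc(Br)c(O)c(OCc2ccccc2)c1
F6 | step 4 | [2-(benzyloxy)-6-bromo-4-methoxyphenoxy](trimethyl)silane | COc1cc(Br)c(O[Si](C)(C)C)c(OCc2ccccc2)c1
F7 | step 14 | benzyl 4-{[2-(benzyloxy)-6-(2-chloro-2-oxoethyl)-4-methoxybenzoyl]oxy}-2-methoxy-6-pentylbenzoate | CCCCCc1cc(OC(=O)c2c(OCc3ccccc3)cc(OC)cc2CC(=O)Cl)cc(OC)c1C(=O)OCc1ccccc1
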